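**Plan**

- Feature: with the ring numbered O1, O2, C3, C4, C5, carbon C3 (CH3, CH2CO2H) is fully substituted and its two-carbon arm ends in oxygen. C3, that arm and its oxygen can therefore be folded back into a 2-methyl-2-alkyloxetane whose tertiary carbon lies within five-ring reach of a hydroperoxide on C5.
- Cuts, in retrosynthetic order: CO2H to CH2OH; the C3–O2 ring bond (oxetane plus C5–OOH); the C5–OO bond and C5 methyl (1,1-disubstituted alkene, from a ketone); the C5–side-chain bond (aldehyde plus Grignard reagent); one C–C bond inside the side chain (triflate plus Grignard reagent).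
- Forward: the carbon chain is joined first, dioxygen is placed on C5, the 1,2-dioxolane (the only ring) closes by opening the oxetane, and oxidation of the arm ends the route.
- Stereochemistry: C3 comes from a Sharpless epoxidation with L-(+)-tartrate, is carried in the oxetane and inverted at ring closure. The side-chain methyl centre is bought as (2R)-3-bromo-2-methylpropan-1-ol.
- C5 is created without control; the pair of C5 epimers is carried through two steps and the cis-dimethyl dioxolane is isolated by chromatography after ring closure.

Key step: step 13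

Remark on the chemistry: the cobalt-mediated peroxidation is assumed to show no useful facial preference at the new peroxide carbon (C2 of the dodecane chain, later ring carbon C5). The silyl peroxide 20 and the hydroperoxide 21 are therefore each handled and numbered as the pair of epimers at that carbon. The pair is parted only after ring closure, where the two isomers differ as cis and trans ring diastereomers. The enantiomeric purity of epoxy alcohol 5 should be checked before going on.

**Route**

Step 1
Reactants: 1 pent-1-en-4-yne
Product: 4 (2E)-3-methylhexa-2,5-dien-1-ol, via alkenyldimethylalane 2 (not isolated), via lithium alkenylalanate 3 (not isolated)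
Conditions: Me3Al (2 equiv), Cp2ZrCl2 (0.25 equiv), CH2Cl2, 0 °C → rt; evaporate; n-BuLi, THF–hexane, −78 → 0 °C; (CH2O)n, rt; aq HCl
Reagents that add atoms: trimethylaluminium C[Al](C)C; formaldehyde (from paraformaldehyde) C=O
Why: Negishi zirconium-catalysed carboalumination adds methyl and aluminium syn across the terminal alkyne with methyl on the internal carbon and leaves the unactivated alkene alone, and the derived alanate is hydroxymethylated by formaldehyde with retention of the (E)-geometry.

Step 2
Reactants: 4 (2E)-3-methylhexa-2,5-dien-1-ol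
Product: 5 [(2S,3S)-3-methyl-3-(prop-2-en-1-yl)oxiran-2-yl]methanol
Conditions: Ti(OiPr)4 (5 mol %), L-(+)-diethyl tartrate (7 mol %), t-BuOOH, 4 Å molecular sieves, CH2Cl2, −20 °C
Reagents that add atoms: tert-butyl hydroperoxide CC(C)(C)OO
Why: Sharpless asymmetric epoxidation touches only the allylic-alcohol double bond, and with the L-(+)-tartrate the oxygen is delivered to the face that gives the (2S,3S)-epoxide, as for geraniol-type (E)-trisubstituted allylic alcohols, which fixes the later oxetane carbon.

Step 3
Reactants: 5 [(2S,3S)-3-methyl-3-(prop-2-en-1-yl)oxiran-2-yl]methanol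
Product: 6 (3S)-3-methylhex-5-ene-1,3-diol
Conditions: NaAlH2(OCH2CH2OMe)2, THF, 0 °C → rt; aq NaOH
Reagents that add atoms: none
Why: In this directed reduction of a 2,3-epoxy alcohol the aluminium alkoxide of the primary hydroxyl delivers hydride internally to C2, so the 1,3-diol forms and the tertiary C3–O bond with its configuration is not touched.

Step 4
Reactants: 6 (3S)-3-methylhex-5-ene-1,3-diol
Product: 8 (2S)-2-methyl-2-(prop-2-en-1-yl)oxetane, via primary monotosylate 7 (not isolated)
Conditions: n-BuLi (1.0 equiv), THF, 0 °C; TsCl (1.0 equiv); n-BuLi (1.0 equiv), 0 → 60 °C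
Reagents that add atoms: none
Why: One-pot sulfonylation of the primary alkoxide and deprotonation of the tertiary hydroxyl lead to a 4-exo-tet Williamson closure at the primary carbon, so the tertiary C–O bond is kept and the stereocentre is retained.

Step 5
Reactants: 8 (2S)-2-methyl-2-(prop-2-en-1-yl)oxetane
Product: 10 2-[(2R)-2-methyloxetan-2-yl]acetaldehyde, via secondary ozonide 9 (not isolated)
Conditions: O3, CH2Cl2, −78 °C; PPh3, −78 °C → rt; used as a cold solution after filtration through silica
Reagents that add atoms: ozone [O-][O+]=O
Why: Ozonolysis with reductive work-up cleaves the only alkene under neutral conditions that spare the oxetane, and the small, elimination-prone aldehyde is kept cold and not concentrated to dryness.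

Step 6
Reactants: 11 (2R)-3-bromo-2-methylpropan-1-ol
Product: 12 (2R)-3-bromo-2-methylpropyl trifluoromethanesulfonate
Conditions: Tf2O, pyridine, CH2Cl2, −78 → −20 °C; used crude
Reagents that add atoms: trifluoromethanesulfonic anhydride O=S(=O)(OS(=O)(=O)C(F)(F)F)C(F)(F)F
Why: Sulfonylation of a primary alcohol with triflic anhydride is routine at low temperature, the primary bromide is inert and the stereocentre is not involved.

Step 7
Reactants: 12 (2R)-3-bromo-2-methylpropyl trifluoromethanesulfonate; 13 (7-bromoheptyl)benzene
Product: 15 [(9R)-10-bromo-9-methyldecyl]benzene, via 7-phenylheptylmagnesium bromide 14 (not isolated)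
Conditions: 13, Mg, THF, 40 °C; then 12, CuBr·SMe2 (5 mol %), Et2O–THF, −40 → −10 °C
Reagents that add atoms: none
Why: In a copper-catalysed alkyl–alkyl Grignard coupling of the Kochi–Tamura type a primary triflate reacts far faster than a primary bromide at low temperature, so the new C–C bond forms at the triflate carbon, the bromide survives for the next step and the adjacent stereocentre is untouched.

Step 8
Reactants: 10 2-[(2R)-2-methyloxetan-2-yl]acetaldehyde; 15 [(9R)-10-bromo-9-methyldecyl]benzene
Product: 17 (4R)-4-methyl-1-[(2R)-2-methyloxetan-2-yl]-12-phenyldodecan-2-ol (both C2 epimers), via side-chain Grignard reagent 16 (not isolated)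
Conditions: 15, Mg, THF, 40 °C; then 10, THF, −78 → −20 °C; sat. aq NH4Cl
Reagents that add atoms: none
Why: Grignard addition of a primary alkylmagnesium bromide to an aldehyde at −78 °C is faster than enolisation, and the new carbinol centre, formed as both epimers, is erased by the oxidation that follows.

Step 9
Reactants: 17 (4R)-4-methyl-1-[(2R)-2-methyloxetan-2-yl]-12-phenyldodecan-2-ol (both C2 epimers)
Product: 18 (4R)-4-methyl-1-[(2R)-2-methyloxetan-2-yl]-12-phenyldodecan-2-one
Conditions: n-Pr4N[RuO4] (5 mol %), N-methylmorpholine N-oxide, 4 Å molecular sieves, CH2Cl2, rt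
Reagents that add atoms: none
Why: Ley–Griffith oxidation turns the secondary alcohol into the ketone under neutral conditions that neither open the oxetane nor disturb the methyl-bearing centre two carbons away.

Step 10
Reactants: 18 (4R)-4-methyl-1-[(2R)-2-methyloxetan-2-yl]-12-phenyldodecan-2-one
Product: 19 (2S)-2-methyl-2-[(4R)-4-methyl-2-methylidene-12-phenyldodecyl]oxetane
Conditions: Cp2TiMe2 (3 equiv), toluene–THF, 65 °C, dark
Reagents that add atoms: dimethyltitanocene [CH3-].[CH3-].[Ti+4].c1cc[cH-]c1.c1cc[cH-]c1
Why: Petasis methylenation goes through a titanium methylidene and an oxatitanacyclobutane without strong base, so the hindered, enolisable ketone with an oxetane in the beta position should give the 1,1-disubstituted alkene without eliminative opening of the four-membered ring.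

Step 11
Reactants: 19 (2S)-2-methyl-2-[(4R)-4-methyl-2-methylidene-12-phenyldodecyl]oxetane
Product: 20 triethyl({(2RS,4R)-2,4-dimethyl-1-[(2R)-2-methyloxetan-2-yl]-12-phenyldodecan-2-yl}peroxy)silane (both C2 epimers)
Conditions: Co(acac)2 (10 mol %), Et3SiH (2 equiv), O2 (1 atm), ClCH2CH2Cl, rt
Reagents that add atoms: dioxygen O=O; triethylsilane CC[SiH](CC)CC
Why: In the Mukaiyama–Isayama reductive peroxidation a cobalt hydride transfers a hydrogen atom to the CH2 terminus, the tertiary radical traps O2 and the peroxide is silylated, which places methyl and peroxide on the future C5 with Markovnikov selectivity; the planar radical is flanked only by distant stereocentres, so the new centre should form as both epimers and the product is taken on as that pair.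

Step 12
Reactants: 20 triethyl({(2RS,4R)-2,4-dimethyl-1-[(2R)-2-methyloxetan-2-yl]-12-phenyldodecan-2-yl}peroxy)silane (both C2 epimers)
Product: 21 (2R)-2-[(2RS,4R)-2-hydroperoxy-2,4-dimethyl-12-phenyldodecyl]-2-methyloxetane (both C2 epimers)
Conditions: n-Bu4NF (1.1 equiv), THF, 0 °C, 10 min; pH 7 buffer
Reagents that add atoms: none
Why: Fluoride cleaves the O–Si bond of a silyl peroxide (standard desilylation) under mildly basic conditions in which a tertiary hydroperoxide and an oxetane both persist, and no stereocentre is touched.

Step 13
Reactants: 21 (2R)-2-[(2RS,4R)-2-hydroperoxy-2,4-dimethyl-12-phenyldodecyl]-2-methyloxetane (both C2 epimers; the 2R epimer carries the target configuration at C5)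
Product: 22 2-{(3S,5R)-3,5-dimethyl-5-[(2R)-2-methyl-10-phenyldecyl]-1,2-dioxolan-3-yl}ethan-1-ol
Conditions: Me3SiOTf (0.2 equiv), CH2Cl2, −78 → −30 °C; aq NaHCO3; SiO2 chromatography, which removes the trans-dimethyl diastereomer formed from the other epimer of 21
Reagents that add atoms: none
Why: The silyl triflate, or the triflic acid it releases on contact with the hydroperoxide, activates the oxetane oxygen, and the terminal oxygen of the tertiary hydroperoxide attacks the tertiary oxetane carbon from the side opposite to the C–O bond in a tight, SN2-like transition state, so that C3–O2 forms while the ring oxygen leaves as the 2-hydroxyethyl arm. The closest known reaction type is the acid-promoted intramolecular opening of 2,2-disubstituted oxetanes by hydroperoxides to 1,2-dioxolanes, supported by the intermolecular perhydrolysis of tertiary oxetanes with inversion. The 1,2-dioxolane closes in a 5-exo-tet mode. The new stereocentre C3 is set by the configuration of the oxetane carbon, which stems from the Sharpless epoxidation, and arrives with inversion, while C5 is only carried through. The step needs attack at the tertiary and not the primary oxetane carbon and no free carbocation: the five-membered transition state (the primary carbon would require a seven-membered endo-type closure), the better charge stabilisation at the tertiary carbon, the release of ring strain and the low temperature secure both. Since both epimers of 21 should cyclise, the cis- and trans-dimethyl dioxolanes arise side by side as ring diastereomers, and the cis isomer 22 is isolated on silica.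

Step 14
Reactants: 22 2-{(3S,5R)-3,5-dimethyl-5-[(2R)-2-methyl-10-phenyldecyl]-1,2-dioxolan-3-yl}ethan-1-ol
Product: 24 2-{(3R,5R)-3,5-dimethyl-5-[(2R)-2-methyl-10-phenyldecyl]-1,2-dioxolan-3-yl}acetic acid, via dioxolanylacetaldehyde 23 (not isolated)
Conditions: TEMPO (7 mol %), NaClO2, NaOCl (2 mol %), MeCN–phosphate buffer pH 6.7, rt; aq KHSO4 to pH 3; final purification by chromatography
Reagents that add atoms: sodium chlorite [Na+].[O-]Cl=O
Why: The one-pot oxoammonium (Anelli-type) oxidation to the aldehyde and Pinnick-type chlorite oxidation to the acid run near neutral pH and should leave the dialkyl peroxide, the benzylic position and all three stereocentres untouched; the descriptor at C3 changes from S to R only because the arm gains priority.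

**Compound list**

1 | pent-1-en-4-yne | C=CCC#C | starting material
2 | dimethyl[(1E)-2-methylpenta-1,4-dien-1-yl]alane | C=CC/C(C)=C/[Al](C)C | intermediate
3 | lithium butyl(dimethyl)[(1E)-2-methylpenta-1,4-dien-1-yl]aluminate | [Li+].C=CC/C(C)=C/[Al-](C)(C)CCCC | intermediate
4 | (2E)-3-methylhexa-2,5-dien-1-ol | C=CC/C(C)=C/CO | intermediate
5 | [(2S,3S)-3-methyl-3-(prop-2-en-1-yl)oxiran-2-yl]methanol | C=CC[C@]1(C)O[C@H]1CO | intermediate
6 | (3S)-3-methylhex-5-ene-1,3-diol | C=CC[C@](C)(O)CCO | intermediate
7 | (3S)-3-hydroxy-3-methylhex-5-en-1-yl 4-methylbenzenesulfonate | C=CC[C@](C)(O)CCOS(=O)(=O)c1ccc(C)cc1 | intermediate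
8 | (2S)-2-methyl-2-(prop-2-en-1-yl)oxetane | C=CC[C@@]1(C)CCO1 | intermediate
9 | 3-{[(2R)-2-methyloxetan-2-yl]methyl}-1,2,4-trioxolane (both configurations at the trioxolane carbon) | C1(C[C@@]2(C)CCO2)OCOO1 | intermediate
10 | 2-[(2R)-2-methyloxetan-2-yl]acetaldehyde | O=CC[C@@]1(C)CCO1 | intermediate
11 | (2R)-3-bromo-2-methylpropan-1-ol | C[C@H](CO)CBr | starting material
12 | (2R)-3-bromo-2-methylpropyl trifluoromethanesulfonate | C[C@H](COS(=O)(=O)C(F)(F)F)CBr | intermediate
13 | (7-bromoheptyl)benzene | BrCCCCCCCc1ccccc1 | starting material
14 | (7-phenylheptyl)magnesium bromide | Br[Mg]CCCCCCCc1ccccc1 | intermediate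
15 | [(9R)-10-bromo-9-methyldecyl]benzene | C[C@H](CCCCCCCCc1ccccc1)CBr | intermediate
16 | [(2R)-2-methyl-10-phenyldecyl]magnesium bromide | C[C@H](CCCCCCCCc1ccccc1)C[Mg]Br | intermediate
17 | (4R)-4-methyl-1-[(2R)-2-methyloxetan-2-yl]-12-phenyldodecan-2-ol (both C2 epimers) | C[C@H](CCCCCCCCc1ccccc1)CC(O)C[C@@]1(C)CCO1 | intermediate
18 | (4R)-4-methyl-1-[(2R)-2-methyloxetan-2-yl]-12-phenyldodecan-2-one | C[C@H](CCCCCCCCc1ccccc1)CC(=O)C[C@@]1(C)CCO1 | intermediate
19 | (2S)-2-methyl-2-[(4R)-4-methyl-2-methylidene-12-phenyldodecyl]oxetane | C[C@H](CCCCCCCCc1ccccc1)CC(=C)C[C@@]1(C)CCO1 | intermediate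
20 | triethyl({(2RS,4R)-2,4-dimethyl-1-[(2R)-2-methyloxetan-2-yl]-12-phenyldodecan-2-yl}peroxy)silane (both C2 epimers, carried as the pair) | C[C@H](CCCCCCCCc1ccccc1)CC(C)(OO[Si](CC)(CC)CC)C[C@@]1(C)CCO1 | intermediate
21 | (2R)-2-[(2RS,4R)-2-hydroperoxy-2,4-dimethyl-12-phenyldodecyl]-2-methyloxetane (both C2 epimers, carried as the pair; the 2R epimer has the target configuration at C5) | C[C@H](CCCCCCCCc1ccccc1)CC(C)(OO)C[C@@]1(C)CCO1 | intermediate
22 | 2-{(3S,5R)-3,5-dimethyl-5-[(2R)-2-methyl-10-phenyldecyl]-1,2-dioxolan-3-yl}ethan-1-ol (cis-dimethyl) | C[C@H](CCCCCCCCc1ccccc1)C[C@]1(C)C[C@](C)(CCO)OO1 | intermediate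
23 | 2-{(3R,5R)-3,5-dimethyl-5-[(2R)-2-methyl-10-phenyldecyl]-1,2-dioxolan-3-yl}acetaldehyde | C[C@H](CCCCCCCCc1ccccc1)C[C@]1(C)C[C@](C)(CC=O)OO1 | intermediate
24 | 2-{(3R,5R)-3,5-dimethyl-5-[(2R)-2-methyl-10-phenyldecyl]-1,2-dioxolan-3-yl}acetic acid | C[C@H](CCCCCCCCc1ccccc1)C[C@]1(C)C[C@](C)(CC(=O)O)OO1 | target

**Count and risks**

Total step count: 14. Longest linear sequence: 12 steps (steps 1–5 and 8–14, from pent-1-en-4-yne); the side-chain branch (steps 6–7) joins at step 8.

Steps most likely to fail:

1. Step 13. The activated oxetane may ionise before the peroxide oxygen arrives, which would erode the configuration at C3 or lead to elimination, or the acid may fragment the tertiary hydroperoxide. The fallback sets out from 19 and comes back at 22, closing the ring from the other end. The oxetane of 19 is opened intermolecularly with anhydrous ethereal H2O2 and catalytic Me3SiOTf at low temperature, with inversion at the tertiary carbon, to give (3R,7R)-3-hydroperoxy-3,7-dimethyl-5-methylidene-15-phenylpentadecan-1-ol F1. Cycloperoxymercuration with Hg(OAc)2 in CH2Cl2 then lets the hydroperoxide, the better nucleophile and placed for five-ring closure, add 5-exo to the mercury-activated 1,1-disubstituted alkene. This gives acetoxy({(5S)-5-(2-hydroxyethyl)-5-methyl-3-[(2R)-2-methyl-10-phenyldecyl]-1,2-dioxolan-3-yl}methyl)mercury F2 as both epimers at the new ring carbon. Reductive demercuration with NaBH4 in aqueous NaOH turns the mercuriomethyl group into the C5 methyl and delivers 22 together with its trans-dimethyl diastereomer, which is removed on silica as in the main route.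

2. Step 8. The small aldehyde may be lost on isolation, or the basic Grignard reagent may enolise it and trigger eliminative opening of the oxetane in place of addition. The fallback sets out from 8 and comes back at 19, replacing carbonyl addition by cross-coupling. Tsuji–Wacker oxidation of 8 (PdCl2, CuCl, O2, DMF–H2O) gives 1-[(2R)-2-methyloxetan-2-yl]propan-2-one F3. Kinetic deprotonation on the methyl side with KN(SiMe3)2 at −78 °C and trapping with N-phenyl-bis(trifluoromethanesulfonimide) gives 3-[(2R)-2-methyloxetan-2-yl]prop-1-en-2-yl trifluoromethanesulfonate F4. Iron-catalysed Kumada-type coupling of F4 with the Grignard reagent 16 (Fe(acac)3, THF–N-methylpyrrolidone, −30 °C) gives 19 directly, so that 10, 17 and 18 are not needed.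

3. Step 10. Methylenation of the doubly branched ketone may be slower than thermal decay of the titanium reagent, or heating may bring about retro-oxa-Michael opening of the oxetane. The fallback sets out from 18 and comes back at 19 through a Peterson olefination. The weakly basic organocerium reagent from Me3SiCH2Li and CeCl3 adds to 18 at −78 °C to give (4R)-4-methyl-1-[(2R)-2-methyloxetan-2-yl]-12-phenyl-2-[(trimethylsilyl)methyl]dodecan-2-ol F5. KH in THF then induces syn-elimination of silanolate to give 19, at a stage where no enolisable carbonyl group is left.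

**Further compounds**

F1 | step 13 | (3R,7R)-3-hydroperoxy-3,7-dimethyl-5-methylidene-15-phenylpentadecan-1-ol | C[C@H](CCCCCCCCc1ccccc1)CC(=C)C[C@](C)(CCO)OO
F2 | step 13 | acetoxy({(5S)-5-(2-hydroxyethyl)-5-methyl-3-[(2R)-2-methyl-10-phenyldecyl]-1,2-dioxolan-3-yl}methyl)mercury (both configurations at ring carbon 3) | C[C@H](CCCCCCCCc1ccccc1)CC1(C[Hg]OC(C)=O)C[C@](C)(CCO)OO1
F3 | step 8 | 1-[(2R)-2-methyloxetan-2-yl]propan-2-one | CC(=O)C[C@@]1(C)CCO1
F4 | step 8 | 3-[(2R)-2-methyloxetan-2-yl]prop-1-en-2-yl trifluoromethanesulfonate | C=C(OS(=O)(=O)C(F)(F)F)C[C@@]1(C)CCO1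
F5 | step 10 | (4R)-4-methyl-1-[(2R)-2-methyloxetan-2-yl]-12-phenyl-2-[(trimethylsilyl)methyl]dodecan-2-ol (both C2 epimers) | C[C@H](CCCCCCCCc1ccccc1)CC(O)(C[Si](C)(C)C)C[C@@]1(C)CCO1
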